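**Retrosynthetic overview** (germacrane numbering: C1 furanone carbonyl, C3 and C10 ether-bridge carbons, C6/C7 lactone ring carbons, C11–C13 methylene lactone; ring A = α-methylene-γ-lactone, ring B = ten-membered carbocycle, ring C = 3(2H)-furanone)
1. Ring C (O, C10, C1, C2, C3) is not closed as such: it grows out of the C9–C10 oxirane of an acyclic epoxy ynone, the oxirane O adding to C3 and water opening C9 (three-membered to five-membered).
2. Enabling feature: C10 carries both the oxirane O and the ynone C1(=O)–C2≡C3, so O and C3 are 1,4-related (5-endo-dig); C10 is quaternary and α to the ketone, so the epoxonium can only open at C9 (inversion gives 9-OH, C10–O is kept).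
3. Rings B and A close together last by intramolecular Barbier-type allylation C6–C7 of a (Z)-enal with a 2-(methoxycarbonyl)allyl acetate; ring C is the turn element.
4. Epoxy ynone from C1–C2 bond formation: catalytic asymmetric alkynylation of an (E)-2-methyl enal with (Z)-3-methylpent-2-en-4-yn-1-ol (C2–C6, C15). The C1 carbinol directs the epoxidation (C9, C10) and is then oxidised away. The enal comes from (R)-glyceraldehyde acetonide (C7–C9, source of C8), methyl acrylate (C11–C13) and a C3 ylide (C10, C1, C14).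
5. Ring order: oxirane, then ring C, then rings B and A; the isovalerate is attached last.

Key step: step 11

Assumption: the ProPhenol antipode in step 8 is taken to be the one that adds the alkynyl group to the Si face of aldehyde 10 (written as (S,S)); should the sense be the reverse, the (R,R)-ligand is used and nothing else changes.

Step 1
Reactants: 1 (R)-2,2-dimethyl-1,3-dioxolane-4-carbaldehyde; 2 methyl acrylate
Product: 3 methyl 2-{[(4R)-2,2-dimethyl-1,3-dioxolan-4-yl](hydroxy)methyl}prop-2-enoate (both C7 epimers)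
Conditions: DABCO (0.5 equiv), 2 (5 equiv, neat), rt
Reagents that add atoms: none
Why: Morita–Baylis–Hillman reaction of an α-alkoxy aldehyde, which joins C7–C11 and brings in C11–C13; the new C7 carbinol centre needs no control because it becomes sp2 in step 2, and C8 is taken over unchanged from 1.

Step 2
Reactants: 3
Product: 5 methyl (2E)-2-[(acetyloxy)methyl]-3-[(4S)-2,2-dimethyl-1,3-dioxolan-4-yl]prop-2-enoate, via secondary acetate 4 (not isolated)
Conditions: Ac2O, pyridine, DMAP (cat.), CH2Cl2, 0 °C; then DABCO (0.2 equiv), THF, 65 °C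
Reagents that add atoms: acetic anhydride, CC(=O)OC(C)=O
Why: O-acetylation followed by the DABCO-mediated SN2′–SN2′ 1,3-transposition of Morita–Baylis–Hillman acetates should give the thermodynamically preferred (E)-2-(acetoxymethyl) enoate, in which both C7 epimers converge and the acetate is placed as the allylic leaving group for step 14.

Step 3
Reactants: 5
Product: 6 methyl (2E,4S)-2-[(acetyloxy)methyl]-4,5-dihydroxypent-2-enoate
Conditions: AcOH/H2O (4:1), 40 °C
Reagents that add atoms: none
Why: Acid-catalysed acetal hydrolysis; the E geometry holds the C8 hydroxyl trans to the ester, so no butenolide can form.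

Step 4
Reactants: 6
Product: 7 methyl (2E,4S)-2-[(acetyloxy)methyl]-4,5-bis[(triethylsilyl)oxy]pent-2-enoate
Conditions: TESCl, imidazole, DMAP (cat.), DMF, 0 °C to rt
Reagents that add atoms: chlorotriethylsilane, CC[Si](Cl)(CC)CC
Why: Routine silylation of both hydroxyls, which prepares the differentiation of C9 from O8 in the next step.

Step 5
Reactants: 7
Product: 8 methyl (2E,4S)-2-[(acetyloxy)methyl]-5-oxo-4-[(triethylsilyl)oxy]pent-2-enoate
Conditions: (COCl)2, DMSO, CH2Cl2, −78 to −40 °C; Et3N, −78 to −20 °C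
Reagents that add atoms: none
Why: Swern oxidation applied directly to a primary triethylsilyl ether, which is cleaved and oxidised in one operation while the secondary silyl ether survives, so the C9 aldehyde is unmasked without a separate deprotection.

Step 6
Reactants: 8; 9 2-(triphenylphosphoranylidene)propanal
Product: 10 methyl (2E,4R,5E)-2-[(acetyloxy)methyl]-6-methyl-7-oxo-4-[(triethylsilyl)oxy]hepta-2,5-dienoate
Conditions: toluene, 80 °C
Reagents that add atoms: none
Why: Wittig olefination with the formyl-stabilised ylide should give the (E)-2-methyl enal (C9=C10 with C14 and C1) under thermodynamic control, and the conjugated product aldehyde is too unreactive towards 9 to be homologated again.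

Step 7
Reactants: 11 (2Z)-3-methylpent-2-en-4-yn-1-ol
Product: 12 triethyl{[(2Z)-3-methylpent-2-en-4-yn-1-yl]oxy}silane
Conditions: TESCl, imidazole, CH2Cl2, 0 °C
Reagents that add atoms: chlorotriethylsilane, CC[Si](Cl)(CC)CC
Why: Silylation of the primary allylic alcohol, which blocks cycloisomerisation of the (Z)-enynol to a furan in the later metal-catalysed steps.

Step 8
Reactants: 10; 12
Product: 13 methyl (2E,4R,5E,7R,10Z)-2-[(acetyloxy)methyl]-7-hydroxy-6,10-dimethyl-4,12-bis[(triethylsilyl)oxy]dodeca-2,5,10-trien-8-ynoate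
Conditions: 12 (2.8 equiv), Me2Zn (2.9 equiv), (S,S)-ProPhenol (20 mol%), Ph3PO (40 mol%), toluene, 4 °C
Reagents that add atoms: none
Why: Dinuclear zinc–ProPhenol-catalysed enantioselective 1,2-addition of the zinc alkynylide of 12 to the α-branched enal, which forms C1–C2 and sets the temporary C1 carbinol as R by catalyst control (Si-face attack).

Step 9
Reactants: 13
Product: 14 methyl (2E,4S,5S,6S,7S,10Z)-2-[(acetyloxy)methyl]-5,6-epoxy-7-hydroxy-6,10-dimethyl-4,12-bis[(triethylsilyl)oxy]dodeca-2,10-dien-8-ynoate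
Conditions: Ti(OiPr)4 (20 mol%), L-(+)-DIPT (24 mol%), TBHP (2 equiv), 4 Å MS, CH2Cl2, −20 °C
Reagents that add atoms: tert-butyl hydroperoxide, CC(C)(C)OO
Why: Sharpless asymmetric epoxidation in the matched sense, in which the titanium-bound (1R) carbinol delivers oxygen to the C9=C10 face anti to its alkynyl group (erythro product), so that C9 and C10 are set by relay from C1 while the alkenes that are not allylic alcohols stay untouched.

Step 10
Reactants: 14
Product: 15 methyl (2E,4S,5S,6R,10Z)-2-[(acetyloxy)methyl]-5,6-epoxy-6,10-dimethyl-7-oxo-4,12-bis[(triethylsilyl)oxy]dodeca-2,10-dien-8-ynoate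
Conditions: Dess–Martin periodinane, NaHCO3, CH2Cl2, 0 °C to rt
Reagents that add atoms: none
Why: Buffered Dess–Martin oxidation of the propargylic alcohol gives the epoxy ynone and erases the relay stereocentre C1 after it has done its work.

Step 11
Reactants: 15
Product: 16 methyl (2E,4S,5R)-2-[(acetyloxy)methyl]-5-hydroxy-5-[(2R)-2-methyl-3-oxo-5-{(2Z)-4-[(triethylsilyl)oxy]but-2-en-2-yl}-2,3-dihydrofuran-2-yl]-4-[(triethylsilyl)oxy]pent-2-enoate
Conditions: Ph3PAuNTf2 (5 mol%), THF/H2O (10:1), rt
Reagents that add atoms: water, O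
Why: Proposed new method: the cationic monovalent gold complex π-activates the ynone C2≡C3, the oxirane oxygen adds to C3 (the vinylogous position of the C1 ketone) to give an oxirane-fused bicyclic epoxonium ion, water opens this ion at C9 by backside attack, and protodeauration at C2 releases the 3(2H)-furanone, so that the three-membered O–C9–C10 ring has grown into the five-membered O–C10–C1–C2–C3 ring. The closest known reactions are the gold-catalysed 5-endo-dig cyclisation of γ-hydroxy ynones to 3(2H)-furanones and the gold-catalysed ring expansion of alkynyl oxiranes to furans in the presence of O-nucleophiles, which also run through attack of the oxirane oxygen on the gold–alkyne complex. Ring C closes in the 5-endo-dig mode and no other ring is formed. C10 keeps its configuration because its C–O bond is never broken, and C9 is inverted stereospecifically (9S oxirane to 9R alcohol), so both centres are controlled by the epoxide made in step 9. The step needs chemoselectivity for the oxirane oxygen over the C6 silyl ether oxygen and over plain hydration of the ynone, and regioselective opening at C9: the triethylsilyl group shields O6, and C10 is quaternary and α to the ketone, so neither SN2 attack nor cation formation is possible there. Hydrolytic opening of the epoxide at C9 before cyclisation of the C10 hydroxyl would lead to the same product with the same configuration, so the two conceivable orders of events converge.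

Step 12
Reactants: 16
Product: 17 methyl (2E,4S,5R)-2-[(acetyloxy)methyl]-5-hydroxy-5-{(2R)-5-[(2Z)-4-hydroxybut-2-en-2-yl]-2-methyl-3-oxo-2,3-dihydrofuran-2-yl}-4-[(triethylsilyl)oxy]pent-2-enoate
Conditions: HF·pyridine, pyridine, THF, 0 °C
Reagents that add atoms: none
Why: Buffered fluoride desilylation, in which the primary allylic triethylsilyl ether should be cleaved much faster than the hindered secondary one at C8.

Step 13
Reactants: 17
Product: 18 methyl (2E,4S,5R)-2-[(acetyloxy)methyl]-5-hydroxy-5-{(2R)-2-methyl-3-oxo-5-[(2Z)-4-oxobut-2-en-2-yl]-2,3-dihydrofuran-2-yl}-4-[(triethylsilyl)oxy]pent-2-enoate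
Conditions: MnO2 (20 equiv), CH2Cl2, rt
Reagents that add atoms: none
Why: MnO2 oxidises only the allylic alcohol and keeps the Z geometry, while the C9 hydroxyl is not allylic and O8 is silylated; 17 is oxidised without storage to avoid addition of its C6 hydroxyl to C3.

Step 14
Reactants: 18
Product: 21 (6S,7S,8S,9R,10R)-9-hydroxy-8-[(triethylsilyl)oxy]-1-oxo-3,10-epoxygermacra-2,4Z,11(13)-trien-12,6-olide, via allylindium species 19 (not isolated), via hydroxy ester 20 (not isolated)
Conditions: Pd(PPh3)4 (10 mol%), InI (2 equiv), THF (2 mM, slow addition), rt; then PPTS (cat.), CH2Cl2, rt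
Reagents that add atoms: none
Why: Barbier-type allylation in which zerovalent palladium ionises the allylic acetate, InI turns the π-allyl complex into a nucleophilic 2-(methoxycarbonyl)allylindium, and this adds to the C6 aldehyde through a closed chair transition state; the C8 substituent cis to CH2In should give the syn adduct (6S), the aldehyde should reach C7 on the face anti to the C8–C9 bond in the rotamer with C8–H eclipsing the double bond (7S), and the C6 alkoxide lactonises to the cis-fused ring A.

Step 15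
Reactants: 21
Product: 22 (6S,7R,8S,9R,10R)-8,9-dihydroxy-1-oxo-3,10-epoxygermacra-2,4Z,11(13)-trien-12,6-olide
Conditions: HF·pyridine, THF, 0 °C to rt
Reagents that add atoms: none
Why: Fluoride cleavage of the secondary silyl ether under conditions that leave the methylene lactone and the furanone untouched (the C7 descriptor changes only through the priority rules).

Step 16
Reactants: 22; 23 3-methylbutanoic anhydride
Product: 24 (6S,7S,8S,9R,10R)-9-hydroxy-1-oxo-3,10-epoxygermacra-2,4Z,11(13)-trien-12,6-olid-8-yl 3-methylbutanoate (CNP0175298.2)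
Conditions: 23 (1.1 equiv), DMAP (0.1 equiv), 2,4,6-collidine, CH2Cl2, −40 to −20 °C
Reagents that add atoms: none
Why: DMAP-catalysed acylation should take place at the less hindered C8 hydroxyl, because the C9 hydroxyl is flanked by the fully substituted C10 and can hydrogen-bond to the C1 carbonyl.

**Compound list**
1 | (R)-2,2-dimethyl-1,3-dioxolane-4-carbaldehyde | CC1(C)OC[C@H](C=O)O1 | starting material
2 | methyl acrylate | C=CC(=O)OC | starting material
3 | methyl 2-{[(4R)-2,2-dimethyl-1,3-dioxolan-4-yl](hydroxy)methyl}prop-2-enoate (C7 epimer mixture, carbinol centre left undefined) | COC(=O)C(=C)C(O)[C@H]1COC(C)(C)O1 | intermediate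
4 | methyl 2-{(acetyloxy)[(4R)-2,2-dimethyl-1,3-dioxolan-4-yl]methyl}prop-2-enoate (C7 epimer mixture) | COC(=O)C(=C)C(OC(C)=O)[C@H]1COC(C)(C)O1 | intermediate
5 | methyl (2E)-2-[(acetyloxy)methyl]-3-[(4S)-2,2-dimethyl-1,3-dioxolan-4-yl]prop-2-enoate | COC(=O)/C(COC(C)=O)=C/[C@H]1COC(C)(C)O1 | intermediate
6 | methyl (2E,4S)-2-[(acetyloxy)methyl]-4,5-dihydroxypent-2-enoate | COC(=O)/C(COC(C)=O)=C/[C@H](O)CO | intermediate
7 | methyl (2E,4S)-2-[(acetyloxy)methyl]-4,5-bis[(triethylsilyl)oxy]pent-2-enoate | COC(=O)/C(COC(C)=O)=C/[C@H](O[Si](CC)(CC)CC)CO[Si](CC)(CC)CC | intermediate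
8 | methyl (2E,4S)-2-[(acetyloxy)methyl]-5-oxo-4-[(triethylsilyl)oxy]pent-2-enoate | COC(=O)/C(COC(C)=O)=C/[C@H](O[Si](CC)(CC)CC)C=O | intermediate
9 | 2-(triphenylphosphoranylidene)propanal | CC(C=O)=P(c1ccccc1)(c1ccccc1)c1ccccc1 | starting material
10 | methyl (2E,4R,5E)-2-[(acetyloxy)methyl]-6-methyl-7-oxo-4-[(triethylsilyl)oxy]hepta-2,5-dienoate | COC(=O)/C(COC(C)=O)=C/[C@H](O[Si](CC)(CC)CC)/C=C(\C)C=O | intermediate
11 | (2Z)-3-methylpent-2-en-4-yn-1-ol | C#C/C(C)=C\CO | starting material
12 | triethyl{[(2Z)-3-methylpent-2-en-4-yn-1-yl]oxy}silane | C#C/C(C)=C\CO[Si](CC)(CC)CC | intermediate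
13 | methyl (2E,4R,5E,7R,10Z)-2-[(acetyloxy)methyl]-7-hydroxy-6,10-dimethyl-4,12-bis[(triethylsilyl)oxy]dodeca-2,5,10-trien-8-ynoate | CC[Si](CC)(CC)OC/C=C(/C)C#C[C@H](O)/C(C)=C/[C@@H](O[Si](CC)(CC)CC)/C=C(\COC(C)=O)C(=O)OC | intermediate
14 | methyl (2E,4S,5S,6S,7S,10Z)-2-[(acetyloxy)methyl]-5,6-epoxy-7-hydroxy-6,10-dimethyl-4,12-bis[(triethylsilyl)oxy]dodeca-2,10-dien-8-ynoate | CC[Si](CC)(CC)OC/C=C(/C)C#C[C@H](O)[C@]1(C)O[C@H]1[C@@H](O[Si](CC)(CC)CC)/C=C(\COC(C)=O)C(=O)OC | intermediate
15 | methyl (2E,4S,5S,6R,10Z)-2-[(acetyloxy)methyl]-5,6-epoxy-6,10-dimethyl-7-oxo-4,12-bis[(triethylsilyl)oxy]dodeca-2,10-dien-8-ynoate | CC[Si](CC)(CC)OC/C=C(/C)C#CC(=O)[C@]1(C)O[C@H]1[C@@H](O[Si](CC)(CC)CC)/C=C(\COC(C)=O)C(=O)OC | intermediate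
16 | methyl (2E,4S,5R)-2-[(acetyloxy)methyl]-5-hydroxy-5-[(2R)-2-methyl-3-oxo-5-{(2Z)-4-[(triethylsilyl)oxy]but-2-en-2-yl}-2,3-dihydrofuran-2-yl]-4-[(triethylsilyl)oxy]pent-2-enoate | CC[Si](CC)(CC)OC/C=C(/C)C1=CC(=O)[C@](C)(O1)[C@H](O)[C@@H](O[Si](CC)(CC)CC)/C=C(\COC(C)=O)C(=O)OC | intermediate
17 | methyl (2E,4S,5R)-2-[(acetyloxy)methyl]-5-hydroxy-5-{(2R)-5-[(2Z)-4-hydroxybut-2-en-2-yl]-2-methyl-3-oxo-2,3-dihydrofuran-2-yl}-4-[(triethylsilyl)oxy]pent-2-enoate | OC/C=C(/C)C1=CC(=O)[C@](C)(O1)[C@H](O)[C@@H](O[Si](CC)(CC)CC)/C=C(\COC(C)=O)C(=O)OC | intermediate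
18 | methyl (2E,4S,5R)-2-[(acetyloxy)methyl]-5-hydroxy-5-{(2R)-2-methyl-3-oxo-5-[(2Z)-4-oxobut-2-en-2-yl]-2,3-dihydrofuran-2-yl}-4-[(triethylsilyl)oxy]pent-2-enoate | O=C/C=C(/C)C1=CC(=O)[C@](C)(O1)[C@H](O)[C@@H](O[Si](CC)(CC)CC)/C=C(\COC(C)=O)C(=O)OC | intermediate
19 | acetato(iodo)indium derivative of 18, trivalent indium bound to C13 in place of the acetoxy group | O=C/C=C(/C)C1=CC(=O)[C@](C)(O1)[C@H](O)[C@@H](O[Si](CC)(CC)CC)/C=C(\C[In](I)OC(C)=O)C(=O)OC | intermediate
20 | methyl 2-[(6S,7S,8S,9R,10R)-6,9-dihydroxy-1-oxo-8-(triethylsilyloxy)-3,10-epoxygermacra-2,4Z-dien-7-yl]prop-2-enoate (ring B closed, ring A still open) | COC(=O)C(=C)[C@H]1[C@@H](O)/C=C(/C)C2=CC(=O)[C@](C)(O2)[C@H](O)[C@H]1O[Si](CC)(CC)CC | intermediate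
21 | (6S,7S,8S,9R,10R)-9-hydroxy-8-[(triethylsilyl)oxy]-1-oxo-3,10-epoxygermacra-2,4Z,11(13)-trien-12,6-olide | C=C1C(=O)O[C@H]2/C=C(/C)C3=CC(=O)[C@](C)(O3)[C@H](O)[C@@H](O[Si](CC)(CC)CC)[C@@H]12 | intermediate
22 | (6S,7R,8S,9R,10R)-8,9-dihydroxy-1-oxo-3,10-epoxygermacra-2,4Z,11(13)-trien-12,6-olide | C=C1C(=O)O[C@H]2/C=C(/C)C3=CC(=O)[C@](C)(O3)[C@H](O)[C@@H](O)[C@@H]12 | intermediate
23 | 3-methylbutanoic anhydride | CC(C)CC(=O)OC(=O)CC(C)C | starting material
24 | (6S,7S,8S,9R,10R)-9-hydroxy-1-oxo-3,10-epoxygermacra-2,4Z,11(13)-trien-12,6-olid-8-yl 3-methylbutanoate | C=C1C(=O)O[C@H]2/C=C(/C)C3=CC(=O)[C@](C)(O3)[C@H](O)[C@@H](OC(=O)CC(C)C)[C@@H]12 | target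

**Step count and risks**
Total steps: 16. Longest linear sequence: 15 steps (steps 1–6 and 8–16, from 1); step 7 is a one-step side branch.

Steps most likely to fail:

Step 11 (proposed new method). The gold–alkyne complex may be intercepted by the C6 silyl ether oxygen or simply hydrated, or the epoxonium ion may not form before the epoxide is opened unselectively. The fallback uses known chemistry and sets out from 15. The epoxide is first opened hydrolytically at C9, the carbon remote from the ketone, with inversion (water, catalytic Sc(OTf)3 or Er(OTf)3, MeCN, 0 °C), to give the anti-9,10-diol ynone F1. The C10 hydroxyl of F1 is then closed onto C3 by the established 5-endo-dig cyclisation of γ-hydroxy ynones to 3(2H)-furanones (Ph3PAuNTf2 in CH2Cl2, or Et2NH in EtOH). This returns to the route at 16.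

Step 14. The ring closure may suffer from poor facial selectivity at C7 relative to C8, from oligomerisation, or from ionisation of the newly formed allylic lactone by zerovalent palladium. The fallback sets out from 17 and closes the ring by allylboration, with no low-valent metal present in the ring-forming event. Borylation of the allylic acetate (B2pin2, Pd2(dba)3 cat., DMSO) should give the allylboronate F2, and MnO2 oxidation then gives the boronate aldehyde F3. In dilute toluene (heat, or Sc(OTf)3 cat.) F3 should cyclise through a closed six-membered transition state, and the resulting C6 borate lactonises. This returns to the route at 21.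

Step 16. Acylation may occur at O9 or at both hydroxyls, and the ester may migrate between O8 and O9 or the free C8 hydroxyl may translactonise under base. The fallback sets out from 21 and fixes the regiochemistry by protection. Silylation of the C9 hydroxyl (TBSOTf, 2,6-lutidine) gives the 9-O-TBS 8-O-TES lactone F4. Selective removal of the more labile triethylsilyl group (HF·pyridine, pyridine, 0 °C) gives the 8-hydroxy 9-O-TBS lactone F5. Acylation with 23 and DMAP gives the 8-isovalerate 9-O-TBS lactone F6, and final desilylation (HF·pyridine, rt) returns to the route at 24.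

**Further compounds**
F1 | step 11 | methyl (2E,4S,5R,6R,10Z)-2-[(acetyloxy)methyl]-5,6-dihydroxy-6,10-dimethyl-7-oxo-4,12-bis[(triethylsilyl)oxy]dodeca-2,10-dien-8-ynoate | CC[Si](CC)(CC)OC/C=C(/C)C#CC(=O)[C@](C)(O)[C@H](O)[C@@H](O[Si](CC)(CC)CC)/C=C(\COC(C)=O)C(=O)OC
F2 | step 14 | pinacol allylboronate of 17 (Bpin on C13 in place of the acetoxy group) | OC/C=C(/C)C1=CC(=O)[C@](C)(O1)[C@H](O)[C@@H](O[Si](CC)(CC)CC)/C=C(\CB2OC(C)(C)C(C)(C)O2)C(=O)OC
F3 | step 14 | pinacol allylboronate of 18 (Bpin on C13, C6 aldehyde) | O=C/C=C(/C)C1=CC(=O)[C@](C)(O1)[C@H](O)[C@@H](O[Si](CC)(CC)CC)/C=C(\CB2OC(C)(C)C(C)(C)O2)C(=O)OC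
F4 | step 16 | 9-O-(tert-butyldimethylsilyl) ether of 21 | C=C1C(=O)O[C@H]2/C=C(/C)C3=CC(=O)[C@](C)(O3)[C@H](O[Si](C)(C)C(C)(C)C)[C@@H](O[Si](CC)(CC)CC)[C@@H]12
F5 | step 16 | 9-O-(tert-butyldimethylsilyl) ether of 22 with free C8 hydroxyl | C=C1C(=O)O[C@H]2/C=C(/C)C3=CC(=O)[C@](C)(O3)[C@H](O[Si](C)(C)C(C)(C)C)[C@@H](O)[C@@H]12
F6 | step 16 | 9-O-(tert-butyldimethylsilyl) ether of 24 | C=C1C(=O)O[C@H]2/C=C(/C)C3=CC(=O)[C@](C)(O3)[C@H](O[Si](C)(C)C(C)(C)C)[C@@H](OC(=O)CC(C)C)[C@@H]12
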